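The indole is disconnected at N1–C7a, so that the pyrrole ring is closed onto a ready-made dibromobenzene by Hemetsberger–Knittel thermolysis. The feature exploited is the para pair of bromines at C4 and C7 of the benzene ring. In the precursor, ethyl (Z)-2-azido-3-(2,5-dibromophenyl)acrylate, the future C4 bromine fills one position ortho to the side chain. This leaves one ortho C–H (future C7a, beside C7–Br) for nitrogen. One metal-free operation thus forms N1–C7a, closes the five-membered ring and fixes the 4,7-pattern. The C2 ester then shields C2 during C3 chlorination and is finally traded for bromine by ipso bromodecarboxylation.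

Key step: step 2

Remark on the chemistry: the target is planar and has no stereogenic element, so it is achiral and no enantiomer has to be selected. The only configuration in the route is the Z alkene of 4. Azide 2 is used as its commercial solution and is never concentrated, and azide 4 is never heated neat.

Step 1
Reactants: 1 2,5-dibromobenzaldehyde; 2 ethyl azidoacetate (excess)
Product: 4 ethyl (Z)-2-azido-3-(2,5-dibromophenyl)acrylate, via aldol adduct 3 (not isolated)
Conditions: NaOEt, EtOH, −15 → 0 °C; sat. aq. NH4Cl quench
Reagents that add atoms: none
Why: Knoevenagel-type aldol condensation (first stage of the Hemetsberger–Knittel sequence): the enolate of 2 adds to the electron-poor, non-enolisable aldehyde to give 3, E1cB loss of hydroxide should deliver the more stable Z alkene (aryl trans to the ester, cis to the azide), ethoxide matches the ester so that alkoxide exchange is degenerate, and low temperature with excess 2 offsets the base lability of the azidoacetate while both C–Br bonds stay untouched.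

Step 2
Reactants: 4 ethyl (Z)-2-azido-3-(2,5-dibromophenyl)acrylate
Product: 8 ethyl 4,7-dibromo-1H-indole-2-carboxylate, via 2H-azirine 5 (not isolated), via vinyl nitrene 6 (not isolated), via 7aH-indole 7 (not isolated)
Conditions: xylenes, reflux (ca. 140 °C), N2; 4 in xylenes added dropwise over 1–2 h, final concentration ≤0.05 M
Reagents that add atoms: none
Why: Heat expels N2 from vinyl azide 4 to give 2H-azirine 5, which at this temperature reopens reversibly by cleavage of its C–N single bond to singlet vinyl nitrene 6. The atoms N, Cα, Cβ, C-ipso and C-ortho of 6 then undergo a 6π five-atom (1,5-) electrocyclisation that makes N1–C7a and gives 7aH-indole 7, and a [1,5]-hydrogen shift from C7a to N1 restores aromaticity in 8; this is the Hemetsberger–Knittel indole synthesis, a known reaction of α-azidocinnamates that tolerates ring halogens. The single ring closed is the pyrrole ring, in an electrocyclic mode that is formally 5-endo-trig at the arene carbon. No stereocentre is created, since the sp3 carbons of 5 and 7 are transient, racemic and erased on aromatisation, and passage through 5 also makes the alkene geometry of 4 uncritical. The selectivity required is between the two ortho carbons, and the substrate secures it: C2′ carries bromine and has no hydrogen to shift, so closure there should be unproductive and reversible, whereas C6′–H beside the C5′ bromine is free and maps onto the 4,7-dibromo pattern only. Chemoselectivity rests on the absence of metal, base and reductant, so both C–Br bonds and the ester are inert, and slow addition into a large volume of boiling solvent keeps the azide dilute, which favours unimolecular closure over bimolecular nitrene decay and meters the gas evolution.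

Step 3
Reactants: 8 ethyl 4,7-dibromo-1H-indole-2-carboxylate
Product: 9 ethyl 4,7-dibromo-3-chloro-1H-indole-2-carboxylate
Conditions: NCS (1.1 equiv), DMF, rt → 50 °C
Reagents that add atoms: N-chlorosuccinimide, O=C1CCC(=O)N1Cl
Why: Electrophilic aromatic chlorination (SEAr) of an indole: C3 is the only open pyrrole carbon and remains the most nucleophilic site, because C2 is held by the ester and C5/C6 lie on a ring deactivated by two bromines, so about one equivalent of NCS in a polar solvent should monochlorinate there despite the peri C4 bromine.

Step 4
Reactants: 9 ethyl 4,7-dibromo-3-chloro-1H-indole-2-carboxylate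
Product: 11 4,7-dibromo-3-chloro-1H-indole-2-carboxylic acid, via lithium carboxylate 10 (not isolated)
Conditions: LiOH·H2O (3 equiv), THF–EtOH–H2O, 40 °C; then 1 M HCl, 0 °C, pH 2, filtration
Reagents that add atoms: lithium hydroxide, [Li+].[OH-]
Why: Ester saponification (BAc2): hydroxide attacks only the ester carbonyl, since the aryl bromides and the C3 chloride lack the activation needed for SNAr, and cold acidification of carboxylate 10 should precipitate acid 11 without the heat it would need to decarboxylate.

Step 5
Reactants: 11 4,7-dibromo-3-chloro-1H-indole-2-carboxylic acid
Product: 12 2,4,7-tribromo-3-chloro-1H-indole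
Conditions: NBS (1.05 equiv), LiOAc (20 mol %), DMF, 0 °C → rt, dark; aq. NaHCO3/Na2S2O3 work-up, deactivated silica, cold and dark storage
Reagents that add atoms: N-bromosuccinimide, O=C1CCC(=O)N1Br
Why: Hunsdiecker-type ipso bromodecarboxylation, known for electron-rich heteroaromatic acids such as pyrrole- and indole-2-carboxylic acids: acetate generates the carboxylate, Br+ from NBS is delivered to C2, the only pyrrole position bearing a group that can leave as an electrofuge, and irreversible loss of CO2 rearomatises the ring, while C3 is blocked by chlorine and C5/C6 are too deactivated to compete.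

Compound list
1 | 2,5-dibromobenzaldehyde | O=Cc1cc(Br)ccc1Br | starting material
2 | ethyl azidoacetate | CCOC(=O)CN=[N+]=[N-] | starting material
3 | ethyl 2-azido-3-(2,5-dibromophenyl)-3-hydroxypropanoate (aldol adduct, racemic mixture of diastereomers, not isolated) | CCOC(=O)C(N=[N+]=[N-])C(O)c1cc(Br)ccc1Br | intermediate
4 | ethyl (Z)-2-azido-3-(2,5-dibromophenyl)acrylate | CCOC(=O)/C(N=[N+]=[N-])=C/c1cc(Br)ccc1Br | intermediate
5 | ethyl 2-(2,5-dibromophenyl)-2H-azirine-3-carboxylate (racemic, not isolated) | CCOC(=O)C1=NC1c1cc(Br)ccc1Br | intermediate
6 | singlet vinyl nitrene, ethyl (Z)-3-(2,5-dibromophenyl)-2-nitrenoacrylate (not isolated) | CCOC(=O)/C([N])=C/c1cc(Br)ccc1Br | intermediate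
7 | ethyl 4,7-dibromo-7aH-indole-2-carboxylate (racemic, not isolated) | CCOC(=O)C1=NC2C(Br)=CC=C(Br)C2=C1 | intermediate
8 | ethyl 4,7-dibromo-1H-indole-2-carboxylate | CCOC(=O)c1cc2c(Br)ccc(Br)c2[nH]1 | intermediate
9 | ethyl 4,7-dibromo-3-chloro-1H-indole-2-carboxylate | CCOC(=O)c1[nH]c2c(Br)ccc(Br)c2c1Cl | intermediate
10 | lithium 4,7-dibromo-3-chloro-1H-indole-2-carboxylate (not isolated) | [Li+].[O-]C(=O)c1[nH]c2c(Br)ccc(Br)c2c1Cl | intermediate
11 | 4,7-dibromo-3-chloro-1H-indole-2-carboxylic acid | OC(=O)c1[nH]c2c(Br)ccc(Br)c2c1Cl | intermediate
12 | 2,4,7-tribromo-3-chloro-1H-indole | Clc1c(Br)[nH]c2c(Br)ccc(Br)c12 | target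

Total step count: 5. Longest linear sequence: 5 (1 → 4 → 8 → 9 → 11 → 12).

Steps most likely to fail

Step 5. Ipso attack may be sluggish on a ring that already carries three halogens. Halogen scrambling at C3 may compete. The light- and acid-sensitive 2-bromoindole may also decay during isolation. The fallback separates loss of CO2 from introduction of bromine. It sets out from 11. Silver(I)-catalysed protodecarboxylation (Ag2CO3 cat., AcOH cat., DMSO, 120 °C), which leaves aryl bromides alone, should give 4,7-dibromo-3-chloro-1H-indole F1. Its only open pyrrole position, C2–H, is then brominated by ordinary SEAr with NBS (1.0 equiv, THF, 0 °C, dark). The sequence comes back to the route at 12.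

Step 2. Material may be lost through bimolecular nitrene decay and tar formation at 140 °C, or the reaction may stall at the azirine stage. The fallback replaces the free nitrene by a metal-bound nitrenoid. It sets out from 4 and uses rhodium(II)-carboxylate-catalysed C–H amination of the vinyl azide (Rh2(O2CC3F7)4, 3–5 mol %, toluene, 4 Å MS, 40–60 °C). This is a known reaction type for α-azidocinnamates. Dinitrogen is lost on the metal and the arene attacks the electrophilic nitrogen at the same free ortho carbon. The aryl bromides are inert to rhodium(II) carboxylates. The fallback comes back at 8 and makes no compound outside the list (F0).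

Step 1. The azidoacetate anion may decompose faster than it adds to the ortho-hindered aldehyde. The reaction may also stall at the aldol stage, or the liberated hydroxide may hydrolyse the ester. The fallback separates C–C bond formation from elimination. It sets out from 1 and 2. The addition is run at −30 °C and quenched cold, so that 3 is isolated. Treatment with MsCl and excess Et3N (CH2Cl2, −20 → 0 °C) converts it into ethyl 2-azido-3-(2,5-dibromophenyl)-3-(methylsulfonyloxy)propanoate F2. This mesylate should eliminate in the same flask by E1cB to the more stable Z alkene. The fallback comes back at 4.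

Further compounds
F1 | step 5 | 4,7-dibromo-3-chloro-1H-indole | Clc1c[nH]c2c(Br)ccc(Br)c12
F0 | step 2 | none | none
F2 | step 1 | ethyl 2-azido-3-(2,5-dibromophenyl)-3-(methylsulfonyloxy)propanoate (racemic mixture of diastereomers) | CCOC(=O)C(N=[N+]=[N-])C(OS(C)(=O)=O)c1cc(Br)ccc1Br
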